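Early in the dawn run Q reaches 10.5% by 6.00 h, while the noon run shows 0.6% at 40.0 h. The proposed steps with D spend one D each and give one G: J gives Z, Z gives L, L gives Q. L may also turn into E by itself.

the same everywhere: J 0.089 M
- noon: D 0.029 M; run made earlier
- dawn: D 0.24 M; run made earlier
- Tuesday's: D 0.0445 M; time 3.0 d
- Saturday's: D 0.267 M; time 3.0 d
- Monday's: D 0.356 M; time 3.0 d

- noon (time / h: Q / %): 2.50: 0.1; 8.00: 0.2; 12.0: 0.5; 20.0: 0; 30.0: 0; 40.0: 0.6
- dawn (time / h: Q / %): 6.00: 10.5; 12.0: 24.2; 20.0: 36.0; 25.0: 40.5; 30.0: 42.6; 40.0: 45.7

(standard deviation of a reading: 0.5 percentage points)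

- steps that have been proposed: J + D -> Z + G; D + Z -> L + G; D + L -> Q + G; L -> E

1. which of these holds the largest part of the J at the end of Tuesday's (Z / J / Q / L)
2. which of these holds the largest part of the J at the end of Saturday's (Z / J / Q / L)
3. which of these holds the largest part of the J at the end of Monday's (Z / J / Q / L)
4. final Q in Saturday's, as a percentage of the J charged

Take the balance of D. Reaching L costs two D per J. Saturday's surplus is 0.0890 M: the D charged less twice the J charged, which is what the last step can draw on. That is about as much as Saturday's J. The dawn surplus is 0.0620 M, and Monday's is 0.178 M. Tuesday's is −0.134 M, negative. There D is the limiting reagent, charged at less than J.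

Two chemists read this differently. The first says Q takes a fixed share of the surplus. The last dawn reading holds 0.0407 M of Q, a share of 65.6%, so Saturday's should reach 65.6% of the J.

The second chemist made the forecast and expects less: “Q stops well short of 100% even though D is nearly sufficient, so L must be leaking to E in competition with L + D.” Her answers are J for Tuesday's, Q for Saturday's, Q for Monday's, and Q at 59% on Saturday's.

    J + D → Z + G (k = 1.10 M⁻¹ h⁻¹)
    D + Z → L + G (k = 1.10 M⁻¹ h⁻¹)
    D + L → Q + G (k = 1.00 M⁻¹ h⁻¹)
    L → E (k = 0.0640 h⁻¹)

Saturday's gives Q 57.4% at 3.00 d, less than the fixed share's figure, and the leaders are J, Q, Q. Z 1.79% and L 1.24% still stand in that flask. By 30.0 d Saturday's holds Q 58.6% and E 41.4%. The surplus less that Q is 0.0368 M, or 13.8% of the D charged, and the flask keeps 13.8%. The neighbour of Saturday's charged with 0.36 M of J has a negative surplus, −0.453 M, and still ends with Q at 3.33%, beside Z at 35.5%.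

(Readings and results are simulated for an exercise; scatter was added.)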